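**Strategy.** The target is a 1,2-diacyl-sn-glycerol with two identical C18 chains, so the route rests on one epoxy-diynoic acid, cut at C7–C8 into a hepta-4,6-diynoate and an eleven-carbon α-chloro aldehyde (C8–C18). The key step exploits the C13=C14–C15=C16 Z,Z-diene, which lies three methylenes (C10–C12) beyond the C8–C9 oxirane ring and is four hydrogens away from a conjugated diyne. Activated zinc turns undeca-6,8-diyn-1-ol into the (6Z,8Z)-dienol, fixing both alkene geometries in one operation while the C4–C7 diyne of the head is still absent. The precursor is a linear C11 diynol, made by Cadiot–Chodkiewicz coupling of 7-bromohept-6-yn-1-ol with but-1-yne.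

Key step: step 3

Remark on chain length: the tail fragment must supply C8–C18, with C10–C12 between oxirane and diene, so the diynol is the eleven-carbon undeca-6,8-diyn-1-ol (from hept-6-yn-1-ol); a ten-carbon diynol would end in a C17 acid.

Remark on configuration: acyl atoms are numbered C1–C18 from the ester carbonyl; read from the SMILES, both oxiranes are trans-(8S,9S) and the glycerol carbon is 2S (a 1,2-diacyl-sn-glycerol).

**Step 1**
Reactants: 1 hept-6-yn-1-ol
Product: 2 7-bromohept-6-yn-1-ol
Conditions: NBS (1.1 equiv), AgNO3 (0.1 equiv), acetone, rt, dark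
Reagents that add atoms: N-bromosuccinimide, O=C1CCC(=O)N1Br
Why: Silver-catalysed electrophilic bromination of a terminal alkyne (via the silver acetylide) should give the 1-bromoalkyne without touching the primary alcohol, and putting the bromine on the involatile alkynol avoids a volatile low-molecular-weight bromoalkyne.

**Step 2**
Reactants: 2 7-bromohept-6-yn-1-ol; 3 but-1-yne
Product: 4 undeca-6,8-diyn-1-ol
Conditions: CuCl (5 mol%), NH2OH·HCl, 30% aq. n-BuNH2, Et2O, 0 °C; 3 (3 equiv, condensed in), 2 added slowly
Reagents that add atoms: none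
Why: Cadiot–Chodkiewicz coupling, in which the copper acetylide of 3 (copper kept monovalent by hydroxylamine) couples with the 1-bromoalkyne to form the C(sp)–C(sp) bond of the unsymmetrical diyne, the excess of the cheap gaseous alkyne suppressing homocoupling of 2.

**Step 3**
Reactants: 4 undeca-6,8-diyn-1-ol
Product: 7 (6Z,8Z)-undeca-6,8-dien-1-ol, via (Z)-undec-6-en-8-yn-1-ol 5 (not isolated), via (Z)-undec-8-en-6-yn-1-ol 6 (not isolated)
Conditions: Zn dust (excess) activated with Cu(OAc)2·H2O then AgNO3, MeOH/H2O 1:1, 45 °C, Ar, followed by GC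
Reagents that add atoms: none
Why: The conjugated diyne binds to the copper- and silver-doped zinc surface, takes up electrons from the metal, and the surface-bound vinyl species are protonated by water/methanol with retention, so that both hydrogens end on the same side of each former triple bond; the first reduction gives the conjugated Z-enynes 5 and 6, which are still activated and are reduced again to the Z,Z-diene 7. The closest known reaction type is the activated-zinc cis-semireduction of conjugated enynes and diynes (Boland reduction). No ring is closed and no stereocentre is formed; the two stereo-elements created are the 6Z and 8Z double bonds, each controlled by syn delivery of hydrogen at the metal surface. The step needs complete reduction of both alkynes without over-reduction or Z-to-E isomerisation, and this should be secured because unconjugated π-bonds, the diene product and the free hydroxyl are inert to the reagent in the neutral protic medium, and because 4 carries no other conjugated alkyne at this stage (the C4–C7 diyne enters only in step 8).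

**Step 4**
Reactants: 7 (6Z,8Z)-undeca-6,8-dien-1-ol
Product: 8 (6Z,8Z)-undeca-6,8-dienal
Conditions: PhI(OAc)2 (1.1 equiv), TEMPO (0.1 equiv), CH2Cl2, rt
Reagents that add atoms: none
Why: Oxoammonium-mediated (TEMPO/PhI(OAc)2) oxidation of a primary alcohol stops at the aldehyde under base-free conditions, and the diene, four carbons from the carbonyl, has no pathway into conjugation or isomerisation.

**Step 5**
Reactants: 8 (6Z,8Z)-undeca-6,8-dienal
Product: 9 (2R,6Z,8Z)-2-chloroundeca-6,8-dienal
Conditions: (5R)-5-benzyl-2,2,3-trimethylimidazolidin-4-one·CF3CO2H (10 mol%), 2,3,4,5,6,6-hexachlorocyclohexa-2,4-dien-1-one (1.2 equiv), acetone, −30 °C; cold pentane, short silica plug, used at once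
Reagents that add atoms: 2,3,4,5,6,6-hexachlorocyclohexa-2,4-dien-1-one, O=C1C(Cl)=C(Cl)C(Cl)=C(Cl)C1(Cl)Cl
Why: Enamine-catalysed asymmetric α-chlorination of an aldehyde, in which the E-enamine of the imidazolidinone is chlorinated by the mild Cl+ donor on the face remote from the benzyl group, which for the (5R) catalyst should set C2 (the future C9) as R, while the closed-shell conditions leave the remote diene alone.

**Step 6**
Reactants: 10 methyl pent-4-ynoate; 11 (bromoethynyl)tri(propan-2-yl)silane
Product: 12 methyl 7-[tri(propan-2-yl)silyl]hepta-4,6-diynoate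
Conditions: CuCl (5 mol%), NH2OH·HCl, 30% aq. n-BuNH2, Et2O, 0 °C
Reagents that add atoms: none
Why: Cadiot–Chodkiewicz coupling of a terminal alkyne with a bulky silyl-capped bromoalkyne, whose silyl group survives the aqueous amine and blocks the far terminus, while the methyl ester is not aminolysed at 0 °C in the short reaction time.

**Step 7**
Reactants: 12 methyl 7-[tri(propan-2-yl)silyl]hepta-4,6-diynoate
Product: 13 methyl hepta-4,6-diynoate
Conditions: Bu4NF (1.1 equiv), wet THF, −20 → 0 °C; aq. NH4Cl; kept cold as a solution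
Reagents that add atoms: none
Why: Fluoride-induced protodesilylation of an alkynylsilane cleaves the C(sp)–Si bond rapidly at low temperature, leaving the ester intact, and the terminal diyne is not concentrated to dryness because such compounds polymerise neat.

**Step 8**
Reactants: 9 (2R,6Z,8Z)-2-chloroundeca-6,8-dienal; 13 methyl hepta-4,6-diynoate
Product: 15 methyl (8S,9R,13Z,15Z)-9-chloro-8-hydroxyoctadeca-13,15-dien-4,6-diynoate, via lithium diynide 14 (not isolated)
Conditions: 13 (1.3 equiv), LiN(SiMe3)2 (1.25 equiv), THF, −78 °C, 20 min; then 9, −78 °C; sat. aq. NH4Cl at −78 °C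
Reagents that add atoms: none
Why: 1,2-Addition of a lithium acetylide to an α-chloro aldehyde under Cornforth (dipole-opposed, polar Felkin–Anh) control, in which the amide base removes the acidic diyne C–H in preference to the ester α-protons at −78 °C and the small sp nucleophile attacks the rotamer with C=O and C–Cl opposed from the side away from the alkyl chain, so that the existing 9R centre sets the new carbinol centre as 8S (1,2-anti chlorohydrin).

**Step 9**
Reactants: 15 methyl (8S,9R,13Z,15Z)-9-chloro-8-hydroxyoctadeca-13,15-dien-4,6-diynoate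
Product: 17 (8S,9S,13Z,15Z)-8,9-epoxyoctadeca-13,15-dien-4,6-diynoic acid, via trans-epoxy methyl ester 16 (not isolated)
Conditions: LiOH·H2O (4 equiv), THF/MeOH/H2O 3:1:1, 0 °C → rt; cold dilute HCl to pH 4, extraction; used without storage
Reagents that add atoms: lithium hydroxide, [Li+].[OH-]
Why: Base-induced chlorohydrin-to-epoxide closure (intramolecular Williamson SN2, 3-exo-tet) inverts C9 and so converts the anti chlorohydrin stereospecifically into the trans-(8S,9S) oxirane, after which hydroxide saponifies the methyl ester in the same flask (acyl–oxygen cleavage) without opening the oxirane or touching the diyne and diene.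

**Step 10**
Reactants: 18 (S)-(2,2-dimethyl-1,3-dioxolan-4-yl)methanol (1,2-O-isopropylidene-sn-glycerol)
Product: 19 3-O-(tert-butyldiphenylsilyl)-1,2-O-isopropylidene-sn-glycerol
Conditions: t-BuPh2SiCl (1.1 equiv), imidazole (2 equiv), DMF, 0 °C → rt
Reagents that add atoms: tert-butyl(chloro)diphenylsilane, CC(C)(C)[Si](Cl)(c1ccccc1)c1ccccc1
Why: Imidazole-promoted silylation of the only free (primary, sn-3) hydroxyl leaves the stereocentre untouched, and the bulky silyl group is chosen because it survives the acetal hydrolysis of step 11 and does not migrate in the diol.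

**Step 11**
Reactants: 19 3-O-(tert-butyldiphenylsilyl)-1,2-O-isopropylidene-sn-glycerol
Product: 20 3-O-(tert-butyldiphenylsilyl)-sn-glycerol
Conditions: AcOH/H2O 4:1, 40 °C
Reagents that add atoms: none
Why: Acid-catalysed acetal hydrolysis frees the sn-1 and sn-2 hydroxyls while the hindered silyl ether is stable to aqueous acetic acid, and no bond to the stereocentre is broken.

**Step 12**
Reactants: 20 3-O-(tert-butyldiphenylsilyl)-sn-glycerol; 17 (8S,9S,13Z,15Z)-8,9-epoxyoctadeca-13,15-dien-4,6-diynoic acid (2.3 equiv)
Product: 22 1,2-bis-O-[(8S,9S,13Z,15Z)-8,9-epoxyoctadeca-13,15-dien-4,6-diynoyl]-3-O-(tert-butyldiphenylsilyl)-sn-glycerol, via sn-1 monoester 21 (not isolated)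
Conditions: DCC (2.5 equiv), DMAP (0.3 equiv), CH2Cl2, 0 °C → rt
Reagents that add atoms: none
Why: Steglich esterification (carbodiimide activation, DMAP acyl transfer) acylates first the primary and then the secondary hydroxyl under neutral conditions that the oxiranes, diynes and dienes tolerate, and the glycerol stereocentre is not involved.

**Step 13**
Reactants: 22 1,2-bis-O-[(8S,9S,13Z,15Z)-8,9-epoxyoctadeca-13,15-dien-4,6-diynoyl]-3-O-(tert-butyldiphenylsilyl)-sn-glycerol
Product: 23 1,2-bis-O-[(8S,9S,13Z,15Z)-8,9-epoxyoctadeca-13,15-dien-4,6-diynoyl]-sn-glycerol (target)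
Conditions: Bu4NF (3 equiv), AcOH (3 equiv), THF, 0 °C → rt; pH 7 buffer; rapid chromatography on H3BO3-doped silica
Reagents that add atoms: none
Why: Fluoride-induced Si–O cleavage buffered with acetic acid, so that the freed sn-3 oxygen is protonated before it can take up the neighbouring acyl group, under conditions to which oxiranes, diynes and dienes are inert.

**Compound list**

1 | hept-6-yn-1-ol | C#CCCCCCO | starting material
2 | 7-bromohept-6-yn-1-ol | OCCCCCC#CBr | intermediate
3 | but-1-yne | CCC#C | starting material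
4 | undeca-6,8-diyn-1-ol | OCCCCCC#CC#CCC | intermediate
5 | (Z)-undec-6-en-8-yn-1-ol | OCCCCC/C=C\C#CCC | intermediate (not isolated)
6 | (Z)-undec-8-en-6-yn-1-ol | OCCCCCC#C/C=C\CC | intermediate (not isolated)
7 | (6Z,8Z)-undeca-6,8-dien-1-ol | OCCCCC/C=C\C=C/CC | intermediate
8 | (6Z,8Z)-undeca-6,8-dienal | O=CCCCC/C=C\C=C/CC | intermediate
9 | (2R,6Z,8Z)-2-chloroundeca-6,8-dienal | O=C[C@H](Cl)CCC/C=C\C=C/CC | intermediate
10 | methyl pent-4-ynoate | C#CCCC(=O)OC | starting material
11 | (bromoethynyl)tri(propan-2-yl)silane | BrC#C[Si](C(C)C)(C(C)C)C(C)C | starting material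
12 | methyl 7-[tri(propan-2-yl)silyl]hepta-4,6-diynoate | COC(=O)CCC#CC#C[Si](C(C)C)(C(C)C)C(C)C | intermediate
13 | methyl hepta-4,6-diynoate | COC(=O)CCC#CC#C | intermediate
14 | methyl 7-lithiohepta-4,6-diynoate (lithium diynide) | COC(=O)CCC#CC#C[Li] | intermediate (not isolated)
15 | methyl (8S,9R,13Z,15Z)-9-chloro-8-hydroxyoctadeca-13,15-dien-4,6-diynoate (anti chlorohydrin) | COC(=O)CCC#CC#C[C@H](O)[C@H](Cl)CCC/C=C\C=C/CC | intermediate
16 | methyl (8S,9S,13Z,15Z)-8,9-epoxyoctadeca-13,15-dien-4,6-diynoate (trans oxirane) | COC(=O)CCC#CC#C[C@@H]1O[C@H]1CCC/C=C\C=C/CC | intermediate (not isolated)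
17 | (8S,9S,13Z,15Z)-8,9-epoxyoctadeca-13,15-dien-4,6-diynoic acid | OC(=O)CCC#CC#C[C@@H]1O[C@H]1CCC/C=C\C=C/CC | intermediate
18 | (S)-(2,2-dimethyl-1,3-dioxolan-4-yl)methanol (1,2-O-isopropylidene-sn-glycerol) | CC1(C)OC[C@H](CO)O1 | starting material
19 | (R)-tert-butyl[(2,2-dimethyl-1,3-dioxolan-4-yl)methoxy]diphenylsilane (3-O-silyl-1,2-O-isopropylidene-sn-glycerol) | CC1(C)OC[C@H](CO[Si](c2ccccc2)(c2ccccc2)C(C)(C)C)O1 | intermediate
20 | (R)-3-[(tert-butyldiphenylsilyl)oxy]propane-1,2-diol (3-O-silyl-sn-glycerol) | OC[C@H](CO[Si](c1ccccc1)(c1ccccc1)C(C)(C)C)O | intermediate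
21 | 1-O-[(8S,9S,13Z,15Z)-8,9-epoxyoctadeca-13,15-dien-4,6-diynoyl]-3-O-(tert-butyldiphenylsilyl)-sn-glycerol (glycerol C2 R) | CC/C=C\C=C/CCC[C@@H]1O[C@H]1C#CC#CCCC(=O)OC[C@H](CO[Si](c1ccccc1)(c1ccccc1)C(C)(C)C)O | intermediate (not isolated)
22 | 1,2-bis-O-[(8S,9S,13Z,15Z)-8,9-epoxyoctadeca-13,15-dien-4,6-diynoyl]-3-O-(tert-butyldiphenylsilyl)-sn-glycerol (glycerol C2 R by CIP, same spatial arrangement as the target) | CC/C=C\C=C/CCC[C@@H]1O[C@H]1C#CC#CCCC(=O)OC[C@H](CO[Si](c1ccccc1)(c1ccccc1)C(C)(C)C)OC(=O)CCC#CC#C[C@@H]1O[C@H]1CCC/C=C\C=C/CC | intermediate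
23 | 1,2-bis-O-[(8S,9S,13Z,15Z)-8,9-epoxyoctadeca-13,15-dien-4,6-diynoyl]-sn-glycerol (glycerol C2 S) | CC/C=C\C=C/CCC[C@@H]1O[C@H]1C#CC#CCCC(=O)OC[C@H](CO)OC(=O)CCC#CC#C[C@@H]1O[C@H]1CCC/C=C\C=C/CC | target

**Step count.** Total: 13 steps. Longest linear sequence: 9 steps (1, 2, 3, 4, 5, 8, 9, 12, 13).

**Steps most likely to fail**

1. Step 8. The basic diynide may enolise the chloro aldehyde and erode configuration at C9, facial discrimination at the carbonyl may be weak, or the ester-bearing nucleophile may condense with itself. Fallback, setting out from 9: lithium (trimethylsilyl)acetylide (ethynyltrimethylsilane, n-BuLi, THF, −78 °C), an ester-free nucleophile of the type for which anti selectivity is well established, should give (3S,4R,8Z,10Z)-4-chloro-1-(trimethylsilyl)trideca-8,10-dien-1-yn-3-ol F1. KOH in EtOH would then close the oxirane and cleave the C–Si bond to give (2S,3S)-2-ethynyl-3-[(4Z,6Z)-nona-4,6-dien-1-yl]oxirane F2. Cadiot–Chodkiewicz coupling of this alkyne (CuCl, NH2OH·HCl, aq. n-BuNH2, 0 °C) with 5-bromopent-4-ynoic acid F3 (from pent-4-ynoic acid, NBS, AgNO3) would form C5–C6 instead of C7–C8 and come back to the route at acid 17.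

2. Step 13. The sn-2 acyl group may migrate to the freed sn-3 oxygen during slow cleavage of the hindered silyl ether, or fluoride may cleave an ester. Fallback, setting out from 18: NaH and 4-methoxybenzyl chloride should give 3-O-(4-methoxybenzyl)-1,2-O-isopropylidene-sn-glycerol F4, and aqueous AcOH the diol 3-O-(4-methoxybenzyl)-sn-glycerol F5. DCC/DMAP with acid 17 would give 1,2-bis-O-[(8S,9S,13Z,15Z)-8,9-epoxyoctadeca-13,15-dien-4,6-diynoyl]-3-O-(4-methoxybenzyl)-sn-glycerol F6. Oxidative debenzylation with DDQ in CH2Cl2/pH 7 buffer at 0 °C, a neutral cleavage that generates no alkoxide, would come back to the route at 23.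

3. Step 3. The reduction may stall at the enyne stage on a poorly activated zinc batch, or over-reduce and isomerise Z to E on prolonged heating. Fallback, setting out from 4: twofold syn-hydroboration with dicyclohexylborane (from BH3·SMe2 and cyclohexene, THF, 0 °C; one extra equivalent for the hydroxyl), then protonolysis of the alkenyl–boron bonds with AcOH (retention of geometry) and oxidative work-up, would give the Z,Z-dienol directly and come back to the route at 7. This fallback makes no new isolable compound (F0).

**Further compounds**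

F1 | step 8 | (3S,4R,8Z,10Z)-4-chloro-1-(trimethylsilyl)trideca-8,10-dien-1-yn-3-ol | C[Si](C)(C)C#C[C@H](O)[C@H](Cl)CCC/C=C\C=C/CC
F2 | step 8 | (2S,3S)-2-ethynyl-3-[(4Z,6Z)-nona-4,6-dien-1-yl]oxirane | C#C[C@@H]1O[C@H]1CCC/C=C\C=C/CC
F3 | step 8 | 5-bromopent-4-ynoic acid | OC(=O)CCC#CBr
F4 | step 13 | (S)-4-{[(4-methoxybenzyl)oxy]methyl}-2,2-dimethyl-1,3-dioxolane (3-O-(4-methoxybenzyl)-1,2-O-isopropylidene-sn-glycerol) | CC1(C)OC[C@H](COCc2ccc(OC)cc2)O1
F5 | step 13 | (R)-3-[(4-methoxybenzyl)oxy]propane-1,2-diol (3-O-(4-methoxybenzyl)-sn-glycerol) | OC[C@H](COCc1ccc(OC)cc1)O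
F6 | step 13 | 1,2-bis-O-[(8S,9S,13Z,15Z)-8,9-epoxyoctadeca-13,15-dien-4,6-diynoyl]-3-O-(4-methoxybenzyl)-sn-glycerol | CC/C=C\C=C/CCC[C@@H]1O[C@H]1C#CC#CCCC(=O)OC[C@H](COCc1ccc(OC)cc1)OC(=O)CCC#CC#C[C@@H]1O[C@H]1CCC/C=C\C=C/CC
F0 | step 3 | none | none
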